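**Plan**

- Retrosynthesis: the two benzyl and two silyl groups come off last. The oxolane is cut at C2–C3, with its C3–CH2OH read as a reduced formyl group. A 2-aryl-oxolane-3-carbaldehyde is the product of a 1,3 O→C shift of a seven-membered vinyl acetal, a 2-aryl-4,5-dihydro-1,3-dioxepine (7→5 ring contraction).
- Enabling feature: in the oxolane, ring O1 and the electron-rich aryl group sit on the same carbon C2 (a masked oxocarbenium carbon). The neighbouring C3 carries a one-carbon unit at the aldehyde level (a masked enol carbon). C4–O and C5–CH2Ar ride on the tether.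
- The seven-membered acetal is cut into a cis-2,3-dihydrobenzofuran-5-carbaldehyde acetal and a cis-2,3-epoxy-1,4-diol; the O–CH=CH unit comes from the epoxide by syn β-elimination.
- Forward: arylacetic acid → ynone → (S)-propargylic alcohol → (Z)-alkene → threo epoxy diol. 5-Iodovanillin → benzylic ether → aryldiazoacetate → dihydrofuran ring (step 10). Union gives the dioxepane ring (step 13), then the enol ether, then the oxolane ring (step 15), then reduction and deprotection.
- Stereochemistry: oxolane C5 from the transfer hydrogenation, C4 from the hydroxyl-directed epoxidation, C3 and C2 from the ring contraction (relay from C4/C5). The cis-(2R,3R) dihydrobenzofuran pair comes from the chiral dirhodium catalyst.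

Key step: step 15

Remark 1: the target is read as (2S,3S,4S,5S) at the oxolane (O1, C2 = aryl carbon; 2,3-trans, 3,4-trans, 4,5-cis, 2,5-cis) and as 2,3-cis-(2R,3R) at the dihydrobenzofuran; the route is built for this isomer.
Remark 2: the (S)-configured dirhodium catalyst is assumed to give the (2R,3S)-ester 16; if the sense of induction on this substrate is opposite, the mirror-image catalyst is used with no other change.

Abbreviations: BMP = 4-(benzyloxy)-3-methoxyphenyl; TBS = tert-butyldimethylsilyl; DHB = (2R,3R)-2-BMP-3-[(TBS-oxy)methyl]-7-methoxy-2,3-dihydro-1-benzofuran-5-yl (2,3-cis).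

**Route**

Step 1
Reactants: 1 2-[4-(benzyloxy)-3-methoxyphenyl]acetic acid
Product: 3 2-BMP-N-methoxy-N-methylacetamide, via acyl imidazole 2 (not isolated)
Conditions: CDI, CH2Cl2, rt; then MeNH(OMe)·HCl, rt
Reagents that add atoms: N,O-dimethylhydroxylamine hydrochloride, CNOC.Cl; 1,1'-carbonyldiimidazole, O=C(n1ccnc1)n1ccnc1 (its imidazolyl group stays only in 2)
Why: Amide coupling through the acyl imidazole, in which the released imidazole frees the amine from its hydrochloride, should give the Weinreb amide that stops acyl substitution at the ketone stage in step 2.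

Step 2
Reactants: 3 2-BMP-N-methoxy-N-methylacetamide; 4 tert-butyldimethyl(prop-2-yn-1-yloxy)silane
Product: 6 1-BMP-5-(TBS-oxy)pent-3-yn-2-one, via lithium acetylide 5 (not isolated)
Conditions: 4, n-BuLi, THF, −78 °C; then 3, −78 → −20 °C; aq. NH4Cl
Reagents that add atoms: n-butyllithium, [Li]CCCC (its lithium stays only in 5)
Why: Weinreb ketone synthesis: the lithium acetylide should add once because the chelated tetrahedral adduct survives until work-up, and the low temperature limits enolisation of the arylacetyl CH2.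

Step 3
Reactants: 6 1-BMP-5-(TBS-oxy)pent-3-yn-2-one
Product: 7 (2S)-1-BMP-5-(TBS-oxy)pent-3-yn-2-ol
Conditions: RuCl[(S,S)-TsDPEN](p-cymene) (1 mol %), i-PrOH, rt
Reagents that add atoms: none
Why: Noyori asymmetric transfer hydrogenation of an alkynyl ketone: the Ru–(S,S)-TsDPEN hydride distinguishes the slim alkynyl group from the sp3 arylmethyl group in its six-membered hydride/proton transfer and should give the (S)-propargylic alcohol, the future C5 of the oxolane.

Step 4
Reactants: 7 (2S)-1-BMP-5-(TBS-oxy)pent-3-yn-2-ol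
Product: 8 (2S,3Z)-1-BMP-5-(TBS-oxy)pent-3-en-2-ol
Conditions: H2 (1 atm), Lindlar catalyst, quinoline, EtOAc, rt
Reagents that add atoms: none
Why: Lindlar semihydrogenation adds H2 syn on poisoned palladium and should give the (Z)-alkene without touching the benzyl or silyl ether.

Step 5
Reactants: 8 (2S,3Z)-1-BMP-5-(TBS-oxy)pent-3-en-2-ol
Product: 9 (1S)-2-BMP-1-{(2R,3S)-3-[(TBS-oxy)methyl]oxiran-2-yl}ethan-1-ol
Conditions: mCPBA, NaHCO3, CH2Cl2, 0 °C
Reagents that add atoms: 3-chloroperoxybenzoic acid, O=C(OO)c1cccc(Cl)c1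
Why: Hydroxyl-directed Prilezhaev epoxidation: allylic 1,3-strain in the (Z)-allylic alcohol puts the carbinol hydrogen in the alkene plane, so the hydrogen-bonded peracid is delivered syn to OH and should set the threo (2R,3S)-epoxide, the future C4 of the oxolane.

Step 6
Reactants: 9 (1S)-2-BMP-1-{(2R,3S)-3-[(TBS-oxy)methyl]oxiran-2-yl}ethan-1-ol
Product: 10 (1S)-2-BMP-1-[(2R,3S)-3-(hydroxymethyl)oxiran-2-yl]ethan-1-ol
Conditions: TBAF, AcOH (1:1), THF, 0 °C → rt
Reagents that add atoms: none
Why: Fluoride-induced desilylation, buffered with acetic acid so that no free alkoxide can start a Payne rearrangement of the epoxy alcohol.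

Step 7
Reactants: 11 4-hydroxy-3-iodo-5-methoxybenzaldehyde (5-iodovanillin); 12 [4-(benzyloxy)-3-methoxyphenyl]methanol
Product: 13 4-(BMP-methoxy)-3-iodo-5-methoxybenzaldehyde
Conditions: PPh3, DIAD, THF, 0 °C → rt
Reagents that add atoms: none
Why: Mitsunobu etherification: the acidic, doubly ortho-substituted phenol should be alkylated by the primary benzylic alcohol through its alkoxyphosphonium ion under neutral conditions that spare the aldehyde and the iodide.

Step 8
Reactants: 13 4-(BMP-methoxy)-3-iodo-5-methoxybenzaldehyde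
Product: 14 2-(BMP-methoxy)-5-(dimethoxymethyl)-1-iodo-3-methoxybenzene
Conditions: HC(OMe)3, MeOH, PPTS (cat.), rt; Et3N quench
Reagents that add atoms: trimethyl orthoformate, COC(OC)OC
Why: Acid-catalysed acetalisation with the orthoformate as water scavenger masks the aldehyde for the carbene, hydride and silylation steps and gives the acetal that is used directly in the fragment union.

Step 9
Reactants: 14 2-(BMP-methoxy)-5-(dimethoxymethyl)-1-iodo-3-methoxybenzene
Product: 15 ethyl 2-[2-(BMP-methoxy)-5-(dimethoxymethyl)-3-methoxyphenyl]-2-diazoacetate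
Conditions: ethyl diazoacetate, Pd(PPh3)4 (5 mol %), Ag2CO3 (0.5 equiv), Et3N, toluene, rt
Reagents that add atoms: ethyl diazoacetate, CCOC(=O)C=[N+]=[N-]
Why: Palladium-catalysed C–H arylation of an acceptor diazo compound: oxidative addition of the aryl iodide, silver-assisted palladation of the diazoacetate carbon and reductive elimination should give the aryldiazoacetate with the diazo group intact at room temperature.

Step 10
Reactants: 15 ethyl 2-[2-(BMP-methoxy)-5-(dimethoxymethyl)-3-methoxyphenyl]-2-diazoacetate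
Product: 16 ethyl (2R,3S)-2-BMP-5-(dimethoxymethyl)-7-methoxy-2,3-dihydro-1-benzofuran-3-carboxylate (2,3-cis)
Conditions: Rh2(S-PTTL)4 (1 mol %), toluene, −60 °C
Reagents that add atoms: none
Why: Dirhodium carbenoid 1,5 C–H insertion into the ether-activated benzylic methylene closes the dihydrofuran ring under kinetic control to the 2,3-cis ester, and the chiral N-phthaloyl-tert-leucinate ligands select one enantiotopic C–H bond, so C2 and C3 should be set together as (2R,3S).

Step 11
Reactants: 16 ethyl (2R,3S)-2-BMP-5-(dimethoxymethyl)-7-methoxy-2,3-dihydro-1-benzofuran-3-carboxylate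
Product: 17 [(2R,3R)-2-BMP-5-(dimethoxymethyl)-7-methoxy-2,3-dihydro-1-benzofuran-3-yl]methanol
Conditions: DIBAL-H, CH2Cl2, −78 → −40 °C; Rochelle salt
Reagents that add atoms: none
Why: Ester reduction with DIBAL-H is non-basic, so the epimerisable C3 (benzylic and alpha to the ester) should keep its cis relation to C2, and the acetal is inert to hydride.

Step 12
Reactants: 17 [(2R,3R)-2-BMP-5-(dimethoxymethyl)-7-methoxy-2,3-dihydro-1-benzofuran-3-yl]methanol
Product: 18 (2R,3R)-2-BMP-3-[(TBS-oxy)methyl]-5-(dimethoxymethyl)-7-methoxy-2,3-dihydro-1-benzofuran (DHB–CH(OMe)2)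
Conditions: TBSCl, imidazole, DMF, rt
Reagents that add atoms: tert-butyldimethylsilyl chloride, CC(C)(C)[Si](C)(C)Cl
Why: Silylation of the primary alcohol under basic conditions keeps the acid-labile dimethyl acetal and blocks the only hydroxyl group that could compete in the acetal exchange of step 13.

Step 13
Reactants: 10 (1S)-2-BMP-1-[(2R,3S)-3-(hydroxymethyl)oxiran-2-yl]ethan-1-ol; 18 DHB–CH(OMe)2
Product: 19 (1R,2S,7S)-2-(BMP-methyl)-4-DHB-3,5,8-trioxabicyclo[5.1.0]octane (C4 epimers)
Conditions: PPTS (10 mol %), CH2Cl2, 5 Å MS, rt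
Reagents that add atoms: none
Why: Acid-catalysed transacetalisation: the electron-rich aryl dimethyl acetal ionises under PPTS and the cis-epoxide holds both hydroxyl-bearing carbons on one side, so the 1,4-diol should close the seven-membered acetal once the sieves take up methanol; the acetal configuration is irrelevant because this carbon becomes sp2 in step 15.

Step 14
Reactants: 19 (1R,2S,7S)-2-(BMP-methyl)-4-DHB-3,5,8-trioxabicyclo[5.1.0]octane
Product: 21 (4S,5S)-4-(BMP-methyl)-2-DHB-5-(TBS-oxy)-4,5-dihydro-1,3-dioxepine (C2 epimers), via lithium alkoxide 20 (not isolated)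
Conditions: LDA, THF, −78 → 0 °C; then TBSCl, DMPU, 0 °C → rt
Reagents that add atoms: tert-butyldimethylsilyl chloride, CC(C)(C)[Si](C)(C)Cl; lithium diisopropylamide, [Li]N(C(C)C)C(C)C (its lithium stays only in 20)
Why: Lithium amide-mediated epoxide to allylic alcohol isomerisation (syn β-elimination through a cyclic transition state) followed by O-silylation: the epoxide oxygen is cis to the arylmethyl group, so the hydrogen on C2 is anti to it and the only syn β-hydrogen is on C6, which should force the O–CH=CH enol ether with retention at the carbinol carbon.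

Step 15
Reactants: 21 (4S,5S)-4-(BMP-methyl)-2-DHB-5-(TBS-oxy)-4,5-dihydro-1,3-dioxepine
Product: 23 [(2S,3R,4S,5S)-5-(BMP-methyl)-2-DHB-4-(TBS-oxy)oxolan-3-yl]methanol, via oxolane-3-carbaldehyde 22 (not isolated)
Conditions: TMSOTf (0.2 equiv), 2,6-di-tert-butyl-4-methylpyridine (0.3 equiv), CH2Cl2, −78 → −30 °C; then NaBH4, MeOH, −78 → 0 °C
Reagents that add atoms: none
Why: TMSOTf silylates the enol oxygen O1 of the dioxepine (O1–C2–O3–C4–C5–C6=C7) and cleaves C2–O1, giving an (E)-aryl oxocarbenium ion O3=C2 tethered to a (Z)-silyl enol ether; C6 then adds to C2 and the silyl group leaves the new formyl oxygen, so the seven-membered ring contracts to the oxolane (old O3, C2, C6, C5, C4) with old C7 as the exocyclic CHO, which borohydride reduces in the same flask. The closest known reaction type is the Lewis acid-induced rearrangement of 2-substituted 4,5-dihydro-1,3-dioxepines to 2,3-disubstituted tetrahydrofuran-3-carbaldehydes, a Petasis–Ferrier-type 1,3 O→C shift that amounts to an intramolecular Mukaiyama aldol addition to an oxocarbenium ion. The oxolane closes in a 5-(enol-exo)-endo-trig mode. Oxolane C3 is set by allylic 1,3-strain: the hydrogen on the silyloxy carbon eclipses the enol double bond and the tether holds the arylmethyl-bearing carbon on one face, so the new bond should form anti to the silyloxy group (3,4-trans). Oxolane C2 is set under thermodynamic control: the para-alkoxy-stabilised cation re-forms on warming and the aryl group should settle trans to the formyl group, which places it cis to the C5 arylmethyl group. The step needs ionisation of the enol C–O bond rather than Ferrier-type loss of the allylic oxygen, which the poorly leaving silyl ether and the donating aryl group secure, and it needs the β-silyloxy aldehyde to survive, which the immediate reduction secures.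

Step 16
Reactants: 23 [(2S,3R,4S,5S)-5-(BMP-methyl)-2-DHB-4-(TBS-oxy)oxolan-3-yl]methanol
Product: 24 (2S,3S,4S,5S)-2-(BMP-methyl)-5-[(2R,3R)-2-BMP-3-(hydroxymethyl)-7-methoxy-2,3-dihydro-1-benzofuran-5-yl]-4-(hydroxymethyl)oxolan-3-ol
Conditions: TBAF, THF, 0 °C → rt; aqueous work-up
Reagents that add atoms: none
Why: Fluoride-induced cleavage of the primary and the secondary silyl ether; no phenol is free at this stage, so the basic fluoride cannot open the dihydrobenzofuran through a quinone methide.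

Step 17
Reactants: 24 (2S,3S,4S,5S)-2-(BMP-methyl)-5-[(2R,3R)-2-BMP-3-(hydroxymethyl)-7-methoxy-2,3-dihydro-1-benzofuran-5-yl]-4-(hydroxymethyl)oxolan-3-ol
Product: 25 (2S,3S,4S,5S)-2-[(4-hydroxy-3-methoxyphenyl)methyl]-5-[(2R,3R)-2-(4-hydroxy-3-methoxyphenyl)-3-(hydroxymethyl)-7-methoxy-2,3-dihydro-1-benzofuran-5-yl]-4-(hydroxymethyl)oxolan-3-ol (CNP0179668.1)
Conditions: H2 (1 atm), 10 % Pd/C, EtOAc–MeOH, rt, stopped at full conversion
Reagents that add atoms: none
Why: Hydrogenolysis of the two aryl benzyl ethers over Pd/C is neutral and should be much faster than cleavage of the cyclic benzylic C–O bonds of the oxolane and the dihydrobenzofuran, so the target should form without epimerising the cis-dihydrobenzofuran.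

**Compound list**

1 | 2-[4-(benzyloxy)-3-methoxyphenyl]acetic acid | COc1cc(CC(=O)O)ccc1OCc1ccccc1 | starting material
2 | 1-{[4-(benzyloxy)-3-methoxyphenyl]acetyl}-1H-imidazole | COc1cc(CC(=O)n2ccnc2)ccc1OCc1ccccc1 | intermediate (not isolated)
3 | 2-BMP-N-methoxy-N-methylacetamide | COc1cc(CC(=O)N(C)OC)ccc1OCc1ccccc1 | intermediate
4 | tert-butyldimethyl(prop-2-yn-1-yloxy)silane | C#CCO[Si](C)(C)C(C)(C)C | starting material
5 | lithium 3-(TBS-oxy)prop-1-yn-1-ide | [Li]C#CCO[Si](C)(C)C(C)(C)C | intermediate (not isolated)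
6 | 1-BMP-5-(TBS-oxy)pent-3-yn-2-one | COc1cc(CC(=O)C#CCO[Si](C)(C)C(C)(C)C)ccc1OCc1ccccc1 | intermediate
7 | (2S)-1-BMP-5-(TBS-oxy)pent-3-yn-2-ol | O[C@@H](Cc1ccc(OCc2ccccc2)c(OC)c1)C#CCO[Si](C)(C)C(C)(C)C | intermediate
8 | (2S,3Z)-1-BMP-5-(TBS-oxy)pent-3-en-2-ol | O[C@@H](Cc1ccc(OCc2ccccc2)c(OC)c1)/C=C\CO[Si](C)(C)C(C)(C)C | intermediate
9 | (1S)-2-BMP-1-{(2R,3S)-3-[(TBS-oxy)methyl]oxiran-2-yl}ethan-1-ol | O[C@@H](Cc1ccc(OCc2ccccc2)c(OC)c1)[C@H]1O[C@H]1CO[Si](C)(C)C(C)(C)C | intermediate
10 | (1S)-2-BMP-1-[(2R,3S)-3-(hydroxymethyl)oxiran-2-yl]ethan-1-ol | O[C@@H](Cc1ccc(OCc2ccccc2)c(OC)c1)[C@H]1O[C@H]1CO | intermediate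
11 | 4-hydroxy-3-iodo-5-methoxybenzaldehyde (5-iodovanillin) | COc1cc(C=O)cc(I)c1O | starting material
12 | [4-(benzyloxy)-3-methoxyphenyl]methanol | COc1cc(CO)ccc1OCc1ccccc1 | starting material
13 | 4-(BMP-methoxy)-3-iodo-5-methoxybenzaldehyde | COc1cc(C=O)cc(I)c1OCc1ccc(OCc2ccccc2)c(OC)c1 | intermediate
14 | 2-(BMP-methoxy)-5-(dimethoxymethyl)-1-iodo-3-methoxybenzene | COc1cc(C(OC)OC)cc(I)c1OCc1ccc(OCc2ccccc2)c(OC)c1 | intermediate
15 | ethyl 2-[2-(BMP-methoxy)-5-(dimethoxymethyl)-3-methoxyphenyl]-2-diazoacetate | COc1cc(C(OC)OC)cc(C(=[N+]=[N-])C(=O)OCC)c1OCc1ccc(OCc2ccccc2)c(OC)c1 | intermediate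
16 | ethyl (2R,3S)-2-BMP-5-(dimethoxymethyl)-7-methoxy-2,3-dihydro-1-benzofuran-3-carboxylate (2,3-cis) | COC(OC)c1cc(OC)c2c(c1)[C@H](C(=O)OCC)[C@H](c1ccc(OCc3ccccc3)c(OC)c1)O2 | intermediate
17 | [(2R,3R)-2-BMP-5-(dimethoxymethyl)-7-methoxy-2,3-dihydro-1-benzofuran-3-yl]methanol | COC(OC)c1cc(OC)c2c(c1)[C@H](CO)[C@H](c1ccc(OCc3ccccc3)c(OC)c1)O2 | intermediate
18 | (2R,3R)-2-BMP-3-[(TBS-oxy)methyl]-5-(dimethoxymethyl)-7-methoxy-2,3-dihydro-1-benzofuran (DHB–CH(OMe)2) | COC(OC)c1cc(OC)c2c(c1)[C@H](CO[Si](C)(C)C(C)(C)C)[C@H](c1ccc(OCc3ccccc3)c(OC)c1)O2 | intermediate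
19 | (1R,2S,7S)-2-(BMP-methyl)-4-DHB-3,5,8-trioxabicyclo[5.1.0]octane (C4 epimers) | O1[C@@H](Cc2ccc(OCc3ccccc3)c(OC)c2)[C@H]2O[C@H]2COC1c1cc(OC)c2c(c1)[C@H](CO[Si](C)(C)C(C)(C)C)[C@H](c1ccc(OCc3ccccc3)c(OC)c1)O2 | intermediate
20 | lithium (4S,5S)-4-(BMP-methyl)-2-DHB-4,5-dihydro-1,3-dioxepin-5-olate (C2 epimers) | O1[C@@H](Cc2ccc(OCc3ccccc3)c(OC)c2)[C@@H](O[Li])C=COC1c1cc(OC)c2c(c1)[C@H](CO[Si](C)(C)C(C)(C)C)[C@H](c1ccc(OCc3ccccc3)c(OC)c1)O2 | intermediate (not isolated)
21 | (4S,5S)-4-(BMP-methyl)-2-DHB-5-(TBS-oxy)-4,5-dihydro-1,3-dioxepine (C2 epimers) | O1[C@@H](Cc2ccc(OCc3ccccc3)c(OC)c2)[C@@H](O[Si](C)(C)C(C)(C)C)C=COC1c1cc(OC)c2c(c1)[C@H](CO[Si](C)(C)C(C)(C)C)[C@H](c1ccc(OCc3ccccc3)c(OC)c1)O2 | intermediate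
22 | (2S,3R,4S,5S)-5-(BMP-methyl)-2-DHB-4-(TBS-oxy)oxolane-3-carbaldehyde | COc1cc(C[C@@H]2O[C@H](c3cc(OC)c4c(c3)[C@H](CO[Si](C)(C)C(C)(C)C)[C@H](c3ccc(OCc5ccccc5)c(OC)c3)O4)[C@@H](C=O)[C@@H]2O[Si](C)(C)C(C)(C)C)ccc1OCc1ccccc1 | intermediate (not isolated)
23 | [(2S,3R,4S,5S)-5-(BMP-methyl)-2-DHB-4-(TBS-oxy)oxolan-3-yl]methanol | COc1cc(C[C@@H]2O[C@H](c3cc(OC)c4c(c3)[C@H](CO[Si](C)(C)C(C)(C)C)[C@H](c3ccc(OCc5ccccc5)c(OC)c3)O4)[C@@H](CO)[C@@H]2O[Si](C)(C)C(C)(C)C)ccc1OCc1ccccc1 | intermediate
24 | (2S,3S,4S,5S)-2-(BMP-methyl)-5-[(2R,3R)-2-BMP-3-(hydroxymethyl)-7-methoxy-2,3-dihydro-1-benzofuran-5-yl]-4-(hydroxymethyl)oxolan-3-ol | COc1cc(C[C@@H]2O[C@H](c3cc(OC)c4c(c3)[C@H](CO)[C@H](c3ccc(OCc5ccccc5)c(OC)c3)O4)[C@@H](CO)[C@@H]2O)ccc1OCc1ccccc1 | intermediate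
25 | (2S,3S,4S,5S)-2-[(4-hydroxy-3-methoxyphenyl)methyl]-5-[(2R,3R)-2-(4-hydroxy-3-methoxyphenyl)-3-(hydroxymethyl)-7-methoxy-2,3-dihydro-1-benzofuran-5-yl]-4-(hydroxymethyl)oxolan-3-ol | COc1cc(C[C@@H]2O[C@H](c3cc(OC)c4c(c3)[C@H](CO)[C@H](c3ccc(O)c(OC)c3)O4)[C@@H](CO)[C@@H]2O)ccc1O | target

**Totals**

Total step count: 17.
Longest linear sequence: 11 steps (steps 1–6 then 13–17 from 1; the branch from 11 through steps 7–12 then 13–17 is equally long).

**Steps most likely to fail**

1. Step 15. The ring may close on the wrong face of the oxocarbenium carbon under kinetic control, putting the aryl group cis to the formyl group. Warming to equilibrate in situ is limited by Friedel–Crafts capture of the cation by the electron-rich arylmethyl ring and by β-elimination of the silyloxy group. Fallback, setting out from 21 and coming back at 23: the ring contraction is run and reduced cold (TMSOTf, −78 °C, then NaBH4), so that the kinetic C2 epimer [(2R,3R,4S,5S)-5-(BMP-methyl)-2-DHB-4-(TBS-oxy)oxolan-3-yl]methanol F1 is isolated. The stereocentre is then set in a separate operation: F1 is treated with BF3·OEt2 (cat.) in CH2Cl2 at −40 → 0 °C. This ionises the benzylic C2–O1 bond to the para-alkoxybenzyl cation and lets the C5 oxygen reclose to the 2,3-trans isomer 23, the acid equilibration known for 2-aryl-tetrahydrofuran lignans; no oxocarbenium ion next to the arylmethyl ring is regenerated.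

2. Step 14. The strong base may deprotonate elsewhere: ring-opening elimination of the aryloxide from the dihydrobenzofuran, or metalation at the epoxide or acetal carbon. Silylation of the hindered lithium alkoxide may also be incomplete. Fallback, setting out from 19 and coming back at 21, without strong base: the epoxide is opened by sodium phenylselenide ((PhSe)2, NaBH4, EtOH) at the carbon remote from the arylmethyl-bearing centre, to give (4S,5R,6R)-4-(BMP-methyl)-2-DHB-6-(phenylselanyl)-1,3-dioxepan-5-ol F2. Oxidation with H2O2 in the presence of pyridine and syn-elimination of the selenoxide, which runs away from the carbinol carbon, should give the allylic alcohol (4S,5S)-4-(BMP-methyl)-2-DHB-4,5-dihydro-1,3-dioxepin-5-ol F3. TBSCl and imidazole in DMF then give 21.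

3. Step 9. Oxidative addition at the hindered, electron-rich aryl iodide may be slow, and the diazo ester may decompose by palladium-carbene dimerisation before coupling. Fallback, setting out from 14 and coming back at 15: the carbon–carbon bond is made first and the diazo group is introduced afterwards. Palladium-catalysed coupling of 14 with the Reformatsky reagent BrZnCH2CO2Et (Pd2(dba)3, XPhos, THF, rt) gives ethyl 2-[2-(BMP-methoxy)-5-(dimethoxymethyl)-3-methoxyphenyl]acetate F4. Regitz diazo transfer (4-acetamidobenzenesulfonyl azide, DBU, MeCN, 0 °C → rt) converts F4 into 15.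

Further compounds
F1 | step 15 | [(2R,3R,4S,5S)-5-(BMP-methyl)-2-DHB-4-(TBS-oxy)oxolan-3-yl]methanol (C2 epimer of 23) | COc1cc(C[C@@H]2O[C@@H](c3cc(OC)c4c(c3)[C@H](CO[Si](C)(C)C(C)(C)C)[C@H](c3ccc(OCc5ccccc5)c(OC)c3)O4)[C@@H](CO)[C@@H]2O[Si](C)(C)C(C)(C)C)ccc1OCc1ccccc1
F2 | step 14 | (4S,5R,6R)-4-(BMP-methyl)-2-DHB-6-(phenylselanyl)-1,3-dioxepan-5-ol (C2 epimers) | O1[C@@H](Cc2ccc(OCc3ccccc3)c(OC)c2)[C@@H](O)[C@H]([Se]c2ccccc2)COC1c1cc(OC)c2c(c1)[C@H](CO[Si](C)(C)C(C)(C)C)[C@H](c1ccc(OCc3ccccc3)c(OC)c1)O2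
F3 | step 14 | (4S,5S)-4-(BMP-methyl)-2-DHB-4,5-dihydro-1,3-dioxepin-5-ol (C2 epimers) | O1[C@@H](Cc2ccc(OCc3ccccc3)c(OC)c2)[C@@H](O)C=COC1c1cc(OC)c2c(c1)[C@H](CO[Si](C)(C)C(C)(C)C)[C@H](c1ccc(OCc3ccccc3)c(OC)c1)O2
F4 | step 9 | ethyl 2-[2-(BMP-methoxy)-5-(dimethoxymethyl)-3-methoxyphenyl]acetate | COc1cc(C(OC)OC)cc(CC(=O)OCC)c1OCc1ccc(OCc2ccccc2)c(OC)c1
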